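At 5.00 h the teal flask has used more starting material than it shows as ring: 85.0% against 33%.

the same everywhere: starting material 30 mM

| flask | activator | temperature | remark | time |
|---|---|---|---|---|
| teal | 0.80 equiv | 5 °C | the very flask that is asked about, followed so far |  |
| violet | 1.6 equiv | 11 °C | run made earlier |  |
| flask | 0.800 equiv | 5 °C |  | 5.0 h |

- teal (time / h: ring / %, starting material / %): 0.417: 19, 64; 1.33: 31, 35; 2.50: 35, 27; 4.00: 36, 20; 5.00: 33, 15
- violet (time / min: ring / %, starting material / %): 5.00: 13, 70; 10.0: 26, 53; 15.0: 35, 41; 20.0: 39, 35; 25.0: 40, 30

(readings scatter by 1.5 percentage points)

- spring: at 5.0 h add activator, 100% of the amount charged, then wait 5.0 h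
- dawn: at 5.0 h raise the temperature by 25 K, then wait 5.0 h
- summer: change nothing and wait 5.0 h more
- dusk: at 5.0 h add starting material, 50.0% of the amount charged, then wait 5.0 h

- ring, in percent of the starting material first charged, at 5.0 h
- which option adds most ring ("none" when 2 percentage points or less is all one gets) (spring / dawn / summer / dusk / none)
- ring present, in percent of the starting material first charged, after spring
- ring present, in percent of the starting material first charged, after dawn

- in percentages every species weighs as the starting material in it: one open dimer counts as two
- for ring the idle adduct is counted in
- additions bring no volume worth counting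
- steps that have been proposed: starting material + activator -> activated form; starting material + activated form -> open dimer; ring <-> isomer of the product; activated form -> ring; activator + ring <-> idle adduct

Teal is the flask in question, so the reckoning works with the fraction left. That reserve is 15.0%. Activated form aside, turning the reserve into ring adds at most 15.0%. The ring reading gives the yield on the used, Y, meaning ring per point of starting material consumed, the integral selectivity: 0.388.

Which numbers matter? A slip of 1.5 percentage points in the reserve moves the prospect of spring by 0.58 points, which is small. The same slip in ring moves the answer to "now" by the full 1.5 points. Y itself matters more, because teal's Y was higher at the first reading, 0.528. The prospect of spring therefore spans 5.8 points to 7.9 points. The remaining 52.0% are open dimer, isomer of the product and activated form, and these readings do not split them. Any gain beyond the reserve has to come out of those points.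

This reckoning commits to 33% now and 38.8% after spring. The forecast says 34.5%, spring, 38% and 25%, for dawn on these grounds: “isomerisation speeds up too and likely reaches equilibrium”.

The flask holds 32.1% at 5.0 h, and the best option is dawn, which gives 49.5%, while spring gives 39.4%.

    starting material + activator → activated form (k = 47.6 M⁻¹ h⁻¹, Ea = 54.0 kJ mol⁻¹)
    starting material + activated form → open dimer (k = 521 M⁻¹ h⁻¹, Ea = 53.0 kJ mol⁻¹)
    ring ⇌ isomer of the product (K = 1.50, k = 0.196 h⁻¹, Ea = 89.0 kJ mol⁻¹, ΔH = −50.0 kJ mol⁻¹)
    activated form → ring (k = 24.9 h⁻¹, Ea = 81.0 kJ mol⁻¹)
    activator + ring ⇌ idle adduct, settled at all times (K = 43.0 M⁻¹, ΔH = −19.0 kJ mol⁻¹)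
    (constants at 5 °C)

That gain of 17 points exceeds the starting material left at 5.00 h, 16.0%, while isomer of the product then stands at 18.4%. On this flask, Y times the fraction left gives 6.2 points, and spring adds 7.3 points. The neighbour with 18 mM keeps 24.7% of its starting material at 5.00 h, so Y gives it 29.2% of ring, and it holds 33.4%.

(The numbers in the tables are simulated for substances that don't exist, and the scatter is random.)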